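Asterelin A is a dibenzofuran bridged from C1 and C7 by two ArCH2–CH2Ar' tethers through a diaryl ether. Each tether is cut at an aryl–CH2 bond into a styrene and an aryl halide. The key step exploits the bond between dibenzofuran C7 and the CH2 of the bridge to the oxygenated diaryl ether ring: hydroboration of a styrene and intramolecular B-alkyl Suzuki–Miyaura coupling onto the C7 chloride close the 18-membered ring and deliver the saturated bridge in one operation. The precursor is an open-chain 7-chlorodibenzofuran carrying a vinyl diaryl ether; a bromide-before-chloride order builds the first bridge by the same reaction.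

Key step: step 8

Remark: the target SMILES holds no stereocentre and no axis or plane descriptor. The macrocycle is assumed to be conformationally mobile, so the constitution alone defines the compound and no enantiocontrol is needed.

Step 1
Reactants: 1 2-bromo-3,5-dimethoxybenzaldehyde; 2 (4-chloro-2-fluorophenyl)boronic acid
Product: 3 4'-chloro-2'-fluoro-4,6-dimethoxy-[1,1'-biphenyl]-2-carbaldehyde
Conditions: Pd(dppf)Cl2 (5 mol%), K2CO3, 1,4-dioxane/H2O (4:1), 90 °C
Reagents that add atoms: none
Why: Suzuki–Miyaura coupling, in which oxidative addition into the formyl-activated C–Br bond of 1 is much faster than into the C–Cl bond of 2 with a dppf-ligated catalyst, so that the tri-ortho-substituted biaryl should form with chloride and fluoride untouched.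

Step 2
Reactants: 3 4'-chloro-2'-fluoro-4,6-dimethoxy-[1,1'-biphenyl]-2-carbaldehyde
Product: 4 4'-chloro-2'-fluoro-4,6-dihydroxy-[1,1'-biphenyl]-2-carbaldehyde
Conditions: BBr3 (4 equiv), CH2Cl2, −78 °C → rt; then H2O
Reagents that add atoms: none
Why: BBr3 ether cleavage (Lewis acid demethylation) should free both phenols, the aldehyde being returned on aqueous work-up and the aryl C–F and C–Cl bonds being inert.

Step 3
Reactants: 4 4'-chloro-2'-fluoro-4,6-dihydroxy-[1,1'-biphenyl]-2-carbaldehyde
Product: 6 7-chloro-3-methoxydibenzo[b,d]furan-1-carbaldehyde, via hydroxydibenzofuran aldehyde 5 (not isolated)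
Conditions: K2CO3 (3 equiv), NMP (0.05 M), 150 °C; then rt, MeI (1.5 equiv)
Reagents that add atoms: iodomethane, CI
Why: Intramolecular SNAr of a 2'-fluorobiaryl-2-olate, the standard fluoride route to dibenzofurans, in which only the phenoxide ortho to the biaryl bond can reach the C–F carbon and close the furan ring, after which the remaining C3 phenoxide is O-methylated in the same flask (Williamson etherification).

Step 4
Reactants: 6 7-chloro-3-methoxydibenzo[b,d]furan-1-carbaldehyde
Product: 7 7-chloro-1-ethenyl-3-methoxydibenzo[b,d]furan
Conditions: Ph3PCH3Br, KOtBu, THF, 0 °C → rt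
Reagents that add atoms: methyltriphenylphosphonium bromide, C[P+](c1ccccc1)(c1ccccc1)c1ccccc1.[Br-]
Why: Wittig methylenation of a non-enolisable aryl aldehyde with the unstabilised ylide should give the styrene, and the aryl chloride and the methyl ether do not react.

Step 5
Reactants: 8 isovanillin (3-hydroxy-4-methoxybenzaldehyde); 9 (4-bromophenyl)boronic acid
Product: 10 3-(4-bromophenoxy)-4-methoxybenzaldehyde
Conditions: Cu(OAc)2 (20 mol%), pyridine, 4 Å MS, CH2Cl2, O2 (1 atm), rt; 9 in excess (2 equiv)
Reagents that add atoms: none
Why: Chan–Lam oxidative C–O coupling transfers the aryl group of the boronic acid to the phenol oxygen at room temperature under Cu(II)/O2 and, unlike a Pd- or Cu(I)-mediated coupling, leaves the C–Br bond and the aldehyde untouched.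

Step 6
Reactants: 10 3-(4-bromophenoxy)-4-methoxybenzaldehyde
Product: 11 2-(4-bromophenoxy)-4-ethenyl-1-methoxybenzene
Conditions: Ph3PCH3Br, KOtBu, THF, 0 °C → rt
Reagents that add atoms: methyltriphenylphosphonium bromide, C[P+](c1ccccc1)(c1ccccc1)c1ccccc1.[Br-]
Why: Wittig methylenation of the aryl aldehyde should give the styrene, and with an alkoxide base there is no halogen–metal exchange at the aryl bromide.

Step 7
Reactants: 7 7-chloro-1-ethenyl-3-methoxydibenzo[b,d]furan; 12 9-borabicyclo[3.3.1]nonane (9-BBN); 11 2-(4-bromophenoxy)-4-ethenyl-1-methoxybenzene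
Product: 14 7-chloro-1-{2-[4-(5-ethenyl-2-methoxyphenoxy)phenyl]ethyl}-3-methoxydibenzo[b,d]furan, via alkylborane 13 (not isolated)
Conditions: 9-BBN (1.1 equiv), THF, 0 °C → rt; then degassed aq. K3PO4, 11, Pd(dppf)Cl2 (5 mol%), THF/DMF, 60 °C
Reagents that add atoms: none
Why: Anti-Markovnikov hydroboration of the styrene with 9-BBN followed by B-alkyl Suzuki–Miyaura coupling, in which residual B–H is destroyed by the aqueous base before 11 is added (so its vinyl group is kept) and the dppf-ligated catalyst activates the C–Br bond of 11 but not the C–Cl bond at dibenzofuran C7.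

Step 8
Reactants: 14 7-chloro-1-{2-[4-(5-ethenyl-2-methoxyphenoxy)phenyl]ethyl}-3-methoxydibenzo[b,d]furan; 12 9-borabicyclo[3.3.1]nonane (9-BBN)
Product: 16 asterelin A di-O-methyl ether, via alkylborane 15 (not isolated)
Conditions: 9-BBN (1.5 equiv), THF, rt; then syringe-pump addition (12 h) to SPhos Pd G3 (15 mol%), degassed aq. K3PO4, THF, 65 °C, final concentration about 2 mM
Reagents that add atoms: none
Why: 9-BBN adds anti-Markovnikov to the only alkene of 14 to give primary alkylborane 15; after base forms the borate, Pd(0)/SPhos inserts into the C7–Cl bond, the tethered alkyl group is transferred from boron to palladium within the same molecule, and C(sp2)–C(sp3) reductive elimination forges the dibenzofuran C7–CH2 bond. The closest known reaction type is the B-alkyl Suzuki–Miyaura macrocyclisation, together with the coupling of alkyl-9-BBN reagents with unactivated aryl chlorides under dialkylbiarylphosphine–Pd catalysis. The 18-membered ring closes end-to-end through a 19-membered palladacycle that contracts on reductive elimination, and the bridge arrives at its final saturated oxidation level. No stereocentre is formed. The step needs ring closure to win over oligomerisation and reductive elimination to win over β-hydride elimination: slow addition to the catalyst at high dilution and the bulky electron-rich ligand should secure both, and the rigid dibenzofuran with the bent diaryl ether holds the two chain ends on the same side. Regiochemistry cannot go astray because 15 carries a single C–B bond and a single C–halogen bond.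

Step 9
Reactants: 16 asterelin A di-O-methyl ether
Product: 17 asterelin A
Conditions: BBr3 (5 equiv), CH2Cl2, −78 °C → rt; then H2O
Reagents that add atoms: none
Why: BBr3 cleavage of the two aryl methyl ethers (Lewis acid demethylation) should free both phenols, while the diaryl ether, the dibenzofuran and the benzylic bridges are stable under these conditions.

Compound list
1 | 2-bromo-3,5-dimethoxybenzaldehyde | COc1cc(OC)c(Br)c(C=O)c1 | starting material
2 | (4-chloro-2-fluorophenyl)boronic acid | OB(O)c1ccc(Cl)cc1F | starting material
3 | 4'-chloro-2'-fluoro-4,6-dimethoxy-[1,1'-biphenyl]-2-carbaldehyde | COc1cc(OC)c(-c2ccc(Cl)cc2F)c(C=O)c1 | intermediate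
4 | 4'-chloro-2'-fluoro-4,6-dihydroxy-[1,1'-biphenyl]-2-carbaldehyde | Oc1cc(O)c(-c2ccc(Cl)cc2F)c(C=O)c1 | intermediate
5 | 7-chloro-3-hydroxydibenzo[b,d]furan-1-carbaldehyde (present as its potassium phenoxide, not isolated) | Oc1cc(C=O)c2c(c1)oc1cc(Cl)ccc12 | intermediate
6 | 7-chloro-3-methoxydibenzo[b,d]furan-1-carbaldehyde | COc1cc(C=O)c2c(c1)oc1cc(Cl)ccc12 | intermediate
7 | 7-chloro-1-ethenyl-3-methoxydibenzo[b,d]furan | COc1cc(C=C)c2c(c1)oc1cc(Cl)ccc12 | intermediate
8 | isovanillin (3-hydroxy-4-methoxybenzaldehyde) | COc1ccc(C=O)cc1O | starting material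
9 | (4-bromophenyl)boronic acid | OB(O)c1ccc(Br)cc1 | starting material
10 | 3-(4-bromophenoxy)-4-methoxybenzaldehyde | COc1ccc(C=O)cc1Oc1ccc(Br)cc1 | intermediate
11 | 2-(4-bromophenoxy)-4-ethenyl-1-methoxybenzene | COc1ccc(C=C)cc1Oc1ccc(Br)cc1 | intermediate
12 | 9-borabicyclo[3.3.1]nonane (9-BBN) | B1C2CCCC1CCC2 | starting material
13 | 9-[2-(7-chloro-3-methoxydibenzo[b,d]furan-1-yl)ethyl]-9-borabicyclo[3.3.1]nonane (not isolated) | COc1cc(CCB2C3CCCC2CCC3)c2c(c1)oc1cc(Cl)ccc12 | intermediate
14 | 7-chloro-1-{2-[4-(5-ethenyl-2-methoxyphenoxy)phenyl]ethyl}-3-methoxydibenzo[b,d]furan | COc1cc(CCc2ccc(Oc3cc(C=C)ccc3OC)cc2)c2c(c1)oc1cc(Cl)ccc12 | intermediate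
15 | 9-BBN adduct of 14 at the terminal vinyl carbon: 9-{2-[3-(4-{2-[7-chloro-3-methoxydibenzo[b,d]furan-1-yl]ethyl}phenoxy)-4-methoxyphenyl]ethyl}-9-borabicyclo[3.3.1]nonane (not isolated) | COc1cc(CCc2ccc(Oc3cc(CCB4C5CCCC4CCC5)ccc3OC)cc2)c2c(c1)oc1cc(Cl)ccc12 | intermediate
16 | asterelin A di-O-methyl ether (18-membered macrocycle, both phenols as methyl ethers) | COc1cc2c3c(c1)oc1cc(ccc13)CCc1ccc(OC)c(c1)Oc1ccc(cc1)CC2 | intermediate
17 | asterelin A | Oc1cc2c3c(c1)oc1cc(ccc13)CCc1ccc(O)c(c1)Oc1ccc(cc1)CC2 | target

Total step count: 9.
Longest linear sequence: 7 steps (steps 1, 2, 3, 4, 7, 8, 9, from compound 1).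

Steps most likely to fail

Step 8. Ring closure may be outrun by intermolecular coupling (oligomerisation), or by β-hydride elimination and protodeboronation of the alkylborane while oxidative addition into the aryl chloride is slow at high dilution. The fallback closes the same ring by olefin metathesis. It sets out from 14. Suzuki–Miyaura vinylation of the C7 chloride (vinylboronic acid pinacol ester, Pd(OAc)2/SPhos, K3PO4, dioxane/H2O, 90 °C) should give 7-ethenyl-1-{2-[4-(5-ethenyl-2-methoxyphenoxy)phenyl]ethyl}-3-methoxydibenzo[b,d]furan F1. Ring-closing metathesis of the two styrenes (second-generation Ru–NHC benzylidene catalyst, toluene, 1 mM, 80 °C, loss of ethene) should give the macrocyclic stilbene F2 as an E/Z mixture that need not be separated. Hydrogenation (H2, Pd/C, EtOAc, rt) would saturate the bridge and come back to the route at 16.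

Step 3. Displacement of the unactivated fluoride may be too slow at a temperature at which the phenoxide-bearing aldehyde survives, so that condensation and decomposition compete with furan closure. The fallback builds the C–O bond by C–H functionalisation instead of SNAr. It sets out from 1. Suzuki–Miyaura coupling with (4-chlorophenyl)boronic acid (Pd(dppf)Cl2, K2CO3, dioxane/H2O, 90 °C) should give 4'-chloro-4,6-dimethoxy-[1,1'-biphenyl]-2-carbaldehyde F3. BBr3 (CH2Cl2, −78 °C → rt) should give 4'-chloro-4,6-dihydroxy-[1,1'-biphenyl]-2-carbaldehyde F4. Phenol-directed Pd(II)-catalysed C–H activation/C–O cyclisation (Pd(OAc)2, IPr, sodium mesitoate, K2CO3, 4,5-diazafluoren-9-one, mesitylene, air, 120 °C) should then give 5; the two ortho C–H bonds of the para-substituted ring are equivalent, so only one dibenzofuran can form. Methylation (MeI, K2CO3, DMF, rt) comes back to the route at 6.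

Step 5. Aryl transfer from boron to the ortho-substituted, electron-poor phenoxide may be slow, so that the boronic acid is lost to protodeboronation, homocoupling and oxidation to the phenol before the ether forms. The fallback is an Ullmann ether synthesis with an aryl iodide as electrophile. It sets out from 8: coupling with 1-bromo-4-iodobenzene (CuI, N,N-dimethylglycine, Cs2CO3, dioxane, 90 °C), in which the C–I bond reacts ahead of the C–Br bond, comes back to the route directly at 10; no compound outside the list is made (F0).

Further compounds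
F1 | step 8 | 7-ethenyl-1-{2-[4-(5-ethenyl-2-methoxyphenoxy)phenyl]ethyl}-3-methoxydibenzo[b,d]furan | COc1cc(CCc2ccc(Oc3cc(C=C)ccc3OC)cc2)c2c(c1)oc1cc(C=C)ccc12
F2 | step 8 | macrocyclic stilbene, the 7,8-didehydro analogue of 16 at the bridge between dibenzofuran C7 and the methoxy-bearing ring (E/Z mixture) | COc1cc2c3c(c1)oc1cc(ccc13)C=Cc1ccc(OC)c(c1)Oc1ccc(cc1)CC2
F3 | step 3 | 4'-chloro-4,6-dimethoxy-[1,1'-biphenyl]-2-carbaldehyde | COc1cc(OC)c(-c2ccc(Cl)cc2)c(C=O)c1
F4 | step 3 | 4'-chloro-4,6-dihydroxy-[1,1'-biphenyl]-2-carbaldehyde | Oc1cc(O)c(-c2ccc(Cl)cc2)c(C=O)c1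
F0 | step 5 | none | none
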